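At early times target and side product B rise together: in Thursday's flask they stand at 30.3% and 23.8% at 3.00 min. Later side product B levels off and target slowly falls.

| setting | Thursday's | Tuesday's | Friday's | Wednesday's | beta | zeta | epsilon | eta |
|---|---|---|---|---|---|---|---|---|
| substrate | 0.30 M | 0.42 M | 0.66 M | 0.30 M | 0.30 M | 0.30 M | 0.30 M (fed, over 20.0 min) | 0.30 M |
| reagent | 2.5 equiv | 2.5 equiv | 2.5 equiv | 3.8 equiv | 2.50 equiv | 2.50 equiv | 2.50 equiv | 2.50 equiv |
| remark | run made earlier | run made earlier | run made earlier | run made earlier | plug flow through a tube for 40 min, no back-mixing | a single well-mixed tank run continuously and read at steady state, 40 min in it on average | a stirred flask in which substrate is dosed at a steady rate over 20.0 min without added volume, worked up at 40 min | everything together in a closed stirred flask, run for 40 min |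
| time |  |  |  |  | 40 min |  | 40 min | 40 min |

| run | time / min | target / % | side product A / % | side product B / % |
|---|---|---|---|---|
| Thursday's | 3.00 | 30.3 | 5.4 | 23.8 |
| Thursday's | 6.00 | 42.1 | 6.5 | 28.7 |
| Thursday's | 10.0 | 46.4 | 8.5 | 32.0 |
| Thursday's | 15.0 | 47.3 | 9.1 | 30.1 |
| Thursday's | 20.0 | 46.1 | 10.4 | 32.2 |
| Thursday's | 25.0 | 43.1 | 11.7 | 30.6 |
| Tuesday's | 3.00 | 37.1 | 5.0 | 27.9 |
| Tuesday's | 5.00 | 45.3 | 6.4 | 30.0 |
| Tuesday's | 8.00 | 49.9 | 5.9 | 31.9 |
| Tuesday's | 12.0 | 49.3 | 7.7 | 31.3 |
| Tuesday's | 15.0 | 50.7 | 5.2 | 31.5 |
| Tuesday's | 25.0 | 46.5 | 8.4 | 33.0 |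
| Tuesday's | 40.0 | 37.8 | 8.7 | 33.1 |
| Friday's | 6.00 | 54.2 | 5.9 | 30.8 |
| Friday's | 12.0 | 54.2 | 6.3 | 30.5 |
| Friday's | 15.0 | 53.0 | 5.6 | 32.8 |
| Friday's | 25.0 | 47.4 | 6.1 | 31.8 |
| Friday's | 30.0 | 46.4 | 5.2 | 34.5 |
| Friday's | 40.0 | 41.4 | 7.0 | 31.1 |
| Wednesday's | 8.00 | 57.8 | 6.1 | 23.0 |
| Wednesday's | 15.0 | 58.0 | 7.1 | 22.3 |
| Wednesday's | 25.0 | 48.7 | 8.6 | 24.8 |
| Wednesday's | 30.0 | 50.2 | 7.3 | 24.0 |
| Wednesday's | 40.0 | 45.0 | 10.7 | 24.2 |

(each reading ± 1 percentage point)

- percent here means substrate units held: one side product B counts as two
- the stated concentrations are those of everything mixed, before any reaction; amounts are the same in each set-up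
- the feed brings no volume worth counting
- the earlier runs were made in a closed, stirred flask

1. the set-up with the highest share of target in all that became target or side product A or side product B or isomer of the product, at the outlet or at the end ("none" if the first two lie within 2 percentage points) (beta / zeta / epsilon / eta / none)
2. share of target in all that became target or side product A or side product B or isomer of the product, at the outlet or at the end, beta
3. share of target in all that became target or side product A or side product B or isomer of the product, at the outlet or at the end, zeta
4. share of target in all that became target or side product A or side product B or isomer of the product, at the outlet or at the end, epsilon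
5. share of target in all that became target or side product A or side product B or isomer of the product, at the outlet or at the end, eta

Take as your zero a flask in which side product B ignores the proportions of the charge. The readings leave that zero. Late side product B reads 30.6% in Thursday's run and 31.1% in Friday's, at twice the strength. Wednesday's run, with 3.8 equiv of reagent, reads less, 24.2%. So side product B follows substrate against reagent, not dilution.

Now read the fall of target in Wednesday's run:

ln(58.0% / 45.0%) / (40.0 min − 15.0 min) = 0.0102 min⁻¹

This is the ageing rate of target, an apparent first-order rate constant. Run it backwards to get the target formed before ageing: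

Thursday's proportions: 56.5%
Wednesday's proportions: 67.5%

Run forwards, Thursday's figure gives 37.6% of the substrate charged at 40 min for the closed flask eta and the tube beta.

Turn the question round. Dosing makes target younger by about 10.0 min. For eta to tie with epsilon, epsilon would have to form as little as 51.0%. But dosing moves the proportions in Wednesday's direction, so I give epsilon and the tank zeta Wednesday's figure, which is higher:

epsilon: formed × exp(−rate × 30.0 min) = 49.8%
zeta: formed / (one + rate × 40 min) = 48.0%

These figures are percent of the substrate charged, not shares of what was converted, and I take them as shares without correcting them. That gap of 1.8 percentage points lies inside the margin of 2 points, so my answer is none.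

The forecast differs, naming epsilon, “Epsilon is best, narrowly”, with 37.5% for beta and eta, 49.5% for zeta and 52.5% for epsilon.

The flasks give 38.5% for beta, 38.5% for eta, 48.1% for zeta and 52.0% for epsilon. The best is epsilon, by 3.9 points, so my none was wrong.

    2 substrate → side product B (k = 0.312 L mol⁻¹ min⁻¹)
    target ⇌ isomer of the product (K = 11.0, k = 0.00869 min⁻¹)
    reagent → decomposition product (k = 9.40 × 10⁻⁶ min⁻¹)
    substrate → side product A (k = 0.0238 min⁻¹)
    substrate + reagent ⇌ target (K = 13.0 L mol⁻¹, k = 0.249 L mol⁻¹ min⁻¹)

In beta, the half-life of substrate by the step to target alone, forward rate only, is 3.7 min, much shorter than the 80 min of target by the forward step to isomer alone. Scaling the share of 48.1% in the tank zeta by the ageing rate to 3 times the residence time gives 30.5%, and the tank gives a share of 32.5%.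

The earlier runs and the new flask are calculated with constants of no real substance; the scatter is artificial.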